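**Strategy.** Everything rests on making C4–C18 inside a temporary δ-lactone. The C16 ketone of the target is carried as an (S)-carbinol; its oxygen, 1,3 to C18, is acylated with 2-bromopentanoic acid (C1–C5), so that samarium diiodide closes the ring O16–C5–C4–C18–C17–C16 by Reformatsky attack of C4 on the C18 aldehyde. One operation forms the bond and sets C4 and C18 by chelate-controlled relay from C16. Later a transannular Claisen condensation passes C5 from O16 to C6, building the real dihydropyranone ring (C4, C5, C6, C19, O, C18) and freeing C16–OH for oxidation. The precursor is a bromo ester dialdehyde on an Achmatowicz-derived tetrahydropyran.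

Key step: step 14

Remarks on the chemistry:
- Numbering follows the target SMILES from left to right: C1–C3 propyl, C4 (propyl-bearing), C5 (enol carbon), C6 (lactone α-carbon), C7, C8, C9 (quaternary), C10, C11 (methyl-bearing), C12 (carbinol), C13, C14, C15 (methyl-bearing), C16 (ketone), C17, C18 (bears the ester oxygen), C19 (lactone carbonyl). O16 is the oxygen on C16.
- Assumption: (S)-4-methyldihydrofuran-2(3H)-one is bought enantiopure. Racemic 2-bromopentanoic acid is used because its stereocentre is erased in step 14.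
- CIP descriptors in names refer to the compound as drawn (some change when a neighbouring group changes); the SMILES in the compound list are definitive.

**Route**

Step 1
Reactants: 1 2-methylfuran; 2 (S)-4-methyldihydrofuran-2(3H)-one
Product: 4 (S)-4-hydroxy-3-methyl-1-(5-methylfuran-2-yl)butan-1-one, via 5-methyl-2-furyllithium 3 (not isolated)
Conditions: n-BuLi, THF, 0 °C; then 2, −78 °C; H2O
Reagents that add atoms: none
Why: C5 lithiation of the furan and acyl substitution on the lactone (organolithium addition, held at the ketone stage by the lithium hemiketal alkoxide at −78 °C) joins C12 to C13 and brings in C15 from the chiral pool unchanged.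

Step 2
Reactants: 4 (S)-4-hydroxy-3-methyl-1-(5-methylfuran-2-yl)butan-1-one
Product: 5 (S)-4-(tert-butyldimethylsilyloxy)-3-methyl-1-(5-methylfuran-2-yl)butan-1-one
Conditions: TBSCl, imidazole, DMF, rt
Reagents that add atoms: tert-butyldimethylsilyl chloride, CC(C)(C)[Si](C)(C)Cl
Why: Standard imidazole-promoted silylation masks the primary C16 alcohol through the reductive, oxidative and Lewis acidic steps that follow.

Step 3
Reactants: 5 (S)-4-(tert-butyldimethylsilyloxy)-3-methyl-1-(5-methylfuran-2-yl)butan-1-one
Product: 6 (1S,3S)-4-(tert-butyldimethylsilyloxy)-3-methyl-1-(5-methylfuran-2-yl)butan-1-ol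
Conditions: RuCl(p-cymene)[(S,S)-TsDPEN] (1 mol %), HCO2H/Et3N (5:2), rt
Reagents that add atoms: none
Why: Noyori asymmetric transfer hydrogenation of the 2-acylfuran delivers hydride to one face under control of the (S,S)-TsDPEN ligand, as for other aryl alkyl ketones, and should set C13 as S.

Step 4
Reactants: 6 (1S,3S)-4-(tert-butyldimethylsilyloxy)-3-methyl-1-(5-methylfuran-2-yl)butan-1-ol
Product: 7 (2S)-2-[(2S)-3-(tert-butyldimethylsilyloxy)-2-methylpropyl]-6-hydroxy-6-methyl-2H-pyran-3(6H)-one (both C9 epimers)
Conditions: NBS, NaHCO3, THF/H2O (4:1), 0 °C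
Reagents that add atoms: water, O
Why: The Achmatowicz rearrangement (bromonium-induced oxidative ring expansion of a furfuryl alcohol) turns the furan into the pyranone hemiketal with C13 untouched, C12 as ketone and C9 at the ketal oxidation level.

Step 5
Reactants: 7 the pyranone hemiketal; 8 allyltrimethylsilane
Product: 9 (2S,6S)-6-allyl-2-[(2S)-3-(tert-butyldimethylsilyloxy)-2-methylpropyl]-6-methyl-2H-pyran-3(6H)-one
Conditions: BF3·OEt2, CH2Cl2, −78 → −40 °C
Reagents that add atoms: none
Why: Lewis acid ionisation of either hemiketal epimer gives one cyclic oxocarbenium ion, which the allylsilane should attack at C9 anti to the C13 side chain (Hosomi–Sakurai type C-glycosylation), setting the quaternary centre with allyl trans to C14.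

Step 6
Reactants: 9 the 6-allyl enone
Product: 11 (2S,4S,6S)-6-allyl-2-[(2S)-3-(tert-butyldimethylsilyloxy)-2-methylpropyl]-4,6-dimethyldihydro-2H-pyran-3(4H)-one, via lithium enolate 10 (not isolated)
Conditions: LiBH(s-Bu)3, THF, −78 °C; then MeI, DMPU, −78 → 0 °C
Reagents that add atoms: iodomethane, CI
Why: Conjugate hydride addition gives enolate 10 regiospecifically and iodomethane should then alkylate C11 on the face away from the axial C9 allyl group (reductive alkylation of an enone), giving the equatorial, thermodynamically preferred methyl epimer without exposing C13 to equilibrating base.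

Step 7
Reactants: 11 the C11-methyl ketone
Product: 12 (2S,3S,4S,6S)-6-allyl-2-[(2S)-3-(tert-butyldimethylsilyloxy)-2-methylpropyl]-4,6-dimethyltetrahydro-2H-pyran-3-ol
Conditions: LiBH(s-Bu)3, THF, −78 °C; H2O
Reagents that add atoms: none
Why: The bulky trialkylborohydride should attack the ring ketone along the equatorial trajectory and give the axial C12 alcohol, cis to both the C11 methyl and the C13 side chain.

Step 8
Reactants: 12 the C12 alcohol
Product: 13 bis-silyl ether, (2S,3S,4S,6S)-6-allyl-3-(tert-butyldimethylsilyloxy)-2-[(2S)-3-(tert-butyldimethylsilyloxy)-2-methylpropyl]-4,6-dimethyltetrahydro-2H-pyran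
Conditions: TBSOTf, 2,6-lutidine, CH2Cl2, 0 °C
Reagents that add atoms: tert-butyldimethylsilyl trifluoromethanesulfonate, CC(C)(C)[Si](C)(C)OS(=O)(=O)C(F)(F)F
Why: The hindered axial alcohol needs the reactive silyl triflate, and the resulting ether protects C12–OH through the later oxidations and base.

Step 9
Reactants: 13 the bis-silyl ether
Product: 14 (2S)-3-[(2S,3S,4S,6S)-6-allyl-3-(tert-butyldimethylsilyloxy)-4,6-dimethyltetrahydro-2H-pyran-2-yl]-2-methylpropan-1-ol
Conditions: HF·pyridine, pyridine, THF, 0 °C
Reagents that add atoms: none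
Why: Buffered HF·pyridine cleaves the unhindered primary silyl ether much faster than the flanked secondary one (selective desilylation), freeing only C16–OH.

Step 10
Reactants: 14 the primary alcohol
Product: 15 (2S)-3-[(2S,3S,4S,6S)-6-allyl-3-(tert-butyldimethylsilyloxy)-4,6-dimethyltetrahydro-2H-pyran-2-yl]-2-methylpropanal
Conditions: Dess–Martin periodinane, NaHCO3, CH2Cl2, 0 °C → rt
Reagents that add atoms: none
Why: Dess–Martin oxidation under buffered, non-basic conditions should give the α-methyl aldehyde without epimerisation at C15, provided it is used at once.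

Step 11
Reactants: 15 the C16 aldehyde
Product: 16 (4S,5S)-6-[(2S,3S,4S,6S)-6-allyl-3-(tert-butyldimethylsilyloxy)-4,6-dimethyltetrahydro-2H-pyran-2-yl]-5-methylhex-1-en-4-ol
Conditions: (−)-Ipc2BOMe, allylMgBr, Et2O, 0 °C → rt; then 15, −78 °C; NaOH, H2O2
Reagents that add atoms: (−)-B-allyldiisopinocampheylborane (made in the flask from (−)-Ipc2BOMe and allylMgBr), C[C@H]1[C@@H](C[C@@H]2C[C@H]1C2(C)C)B(CC=C)[C@@H]3C[C@@H]4C[C@H]([C@H]3C)C4(C)C; allylmagnesium bromide, C=CC[Mg]Br
Why: Brown allylboration through a chair transition state, with reagent control from the isopinocampheyl groups reinforced by the Felkin preference of the α-methyl aldehyde, should set C16 as S, the disposable stereocentre that steers the key step.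

Step 12
Reactants: 16 the homoallylic alcohol; 17 2-bromopentanoic acid (racemic)
Product: 18 2-bromopentanoate of 16 at O16 (both epimers at the bromine-bearing carbon)
Conditions: DCC, DMAP (cat.), CH2Cl2, 0 °C → rt
Reagents that add atoms: none
Why: Steglich esterification attaches C1–C5 to O16, and the configuration at the bromine-bearing carbon does not matter because that carbon becomes an enolate.

Step 13
Reactants: 18 the bromo ester diene
Product: 19 dialdehyde, 18 with both vinyl groups cleaved to formyl groups (C7 and C18 aldehydes)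
Conditions: O3, CH2Cl2, −78 °C; then Me2S
Reagents that add atoms: ozone, [O-][O+]=O
Why: Ozonolysis with reductive work-up cleaves both terminal alkenes in one operation, giving the C18 aldehyde for the key step and the C7 aldehyde for the later macrocyclisation; the β-acyloxy aldehyde is used crude to avoid elimination.

Step 14
Reactants: 19 the bromo ester dialdehyde
Product: 21 (3R,4R,6S)-4-hydroxy-3-propyl-6-[(2S)-1-{(2S,3S,4S,6R)-3-(tert-butyldimethylsilyloxy)-4,6-dimethyl-6-(2-oxoethyl)tetrahydro-2H-pyran-2-yl}propan-2-yl]tetrahydro-2H-pyran-2-one, via samarium enolate 20 (not isolated)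
Conditions: SmI2 (2.5 equiv), THF, −78 °C; pH 7 buffer
Reagents that add atoms: none
Why: Two single-electron transfers from SmI2 cleave the C4–Br bond and give the trivalent samarium ester enolate 20, whose metal stays on the enolate oxygen and chelates the C18 aldehyde oxygen, so that C4 adds to C18 through a rigid bicyclic chair-like transition state; the closest known reaction type is the SmI2-promoted intramolecular Reformatsky cyclisation of β-(α-bromoacyloxy) aldehydes to β-hydroxy-δ-valerolactones. The ring closed is the six-membered temporary lactone O16–C5–C4–C18–C17–C16, formed in a 6-(enolendo)-exo-trig aldol mode. C18 is controlled by C16: with the C16 substituent equatorial and the chelated aldehyde oxygen axial, the new hydroxyl should come out trans to the C16 substituent, which for 16S means 18R. C4 is controlled by the enolate geometry: the propyl group sits cis to the samarium-bound oxygen to avoid allylic strain with the ring-forming alkoxy side, ends up equatorial and cis to the C18 hydroxyl, which means 4R. The step needs chemoselectivity for the bromide over two aldehydes and for the C18 over the C7 aldehyde; the first rests on the much faster reduction of α-bromo esters at −78 °C, the second on the fact that only C18 can reach the enolate within a six-membered chelate.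

Step 15
Reactants: 21 the hydroxy lactone aldehyde; 22 diethylphosphonoacetic acid
Product: 23 diethylphosphonoacetate of 21 at the C18 oxygen
Conditions: DCC, DMAP (cat.), CH2Cl2, 0 °C
Reagents that add atoms: none
Why: Carbodiimide esterification of the axial C18 alcohol installs C19 and C6 together with the phosphonate needed for ring closure, under conditions too mild to enolise the lactone.

Step 16
Reactants: 23 the phosphonoacetate aldehyde
Product: 24 (E)-configured 13-membered macrocyclic enoate (C6=C7) still carrying the temporary δ-lactone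
Conditions: LiCl, i-Pr2NEt, MeCN, 1 mM, rt
Reagents that add atoms: none
Why: Horner–Wadsworth–Emmons olefination under Masamune–Roush conditions and high dilution joins C6 to C7 and closes the macrolactone with an amine base too weak to deprotonate the δ-lactone.

Step 17
Reactants: 24 the macrocyclic enoate
Product: 25 saturated bis-lactone (13-membered macrolactone bridged by the temporary δ-lactone)
Conditions: H2 (1 atm), Pd/C, EtOAc, rt
Reagents that add atoms: none
Why: Heterogeneous hydrogenation saturates the only C=C bond and leaves C6 as the single unhindered α-methylene of the macrolactone.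

Step 18
Reactants: 25 the saturated bis-lactone
Product: 26 12-O-tert-butyldimethylsilyl-16-hydroxy compound (target skeleton with 16S carbinol in place of the ketone)
Conditions: LiN(SiMe3)2 (3 equiv), THF, −78 → −20 °C; aq. HCl to pH 3
Reagents that add atoms: none
Why: Kinetic deprotonation of the C6 methylene gives an ester enolate that the axial C18 oxygen holds directly over the δ-lactone carbonyl C5, so that a 6-exo-trig Claisen (Dieckmann-type) condensation, loss of the C16 alkoxide from the tetrahedral intermediate and deprotonation of the β-keto lactone should deliver the 4-hydroxy-5,6-dihydropyran-2-one without touching C4 or C18.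

Step 19
Reactants: 26 the 16-hydroxy pyranone
Product: 27 12-O-tert-butyldimethylsilyl derivative of the target
Conditions: Dess–Martin periodinane, NaHCO3, CH2Cl2, 0 °C
Reagents that add atoms: none
Why: Buffered Dess–Martin oxidation turns the secondary C16 alcohol into the ketone under non-basic conditions, so that the β-acyloxy ketone just formed cannot eliminate and C15 is not epimerised.

Step 20
Reactants: 27 12-O-silyl derivative of the target
Product: 28 target
Conditions: HF·pyridine, THF, 0 °C → rt
Reagents that add atoms: none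
Why: Desilylation with HF·pyridine under mildly acidic conditions removes the last protecting group without base and should give the target.

**Compound list**

1 | 2-methylfuran | Cc1ccco1 | starting material
2 | (S)-4-methyldihydrofuran-2(3H)-one | O=C1C[C@H](C)CO1 | starting material
3 | 5-methyl-2-furyllithium | Cc1ccc([Li])o1 | intermediate (not isolated)
4 | (S)-4-hydroxy-3-methyl-1-(5-methylfuran-2-yl)butan-1-one | Cc1ccc(o1)C(=O)C[C@H](C)CO | intermediate
5 | (S)-4-(tert-butyldimethylsilyloxy)-3-methyl-1-(5-methylfuran-2-yl)butan-1-one | Cc1ccc(o1)C(=O)C[C@H](C)CO[Si](C)(C)C(C)(C)C | intermediate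
6 | (1S,3S)-4-(tert-butyldimethylsilyloxy)-3-methyl-1-(5-methylfuran-2-yl)butan-1-ol | Cc1ccc(o1)[C@H](C[C@H](C)CO[Si](C)(C)C(C)(C)C)O | intermediate
7 | (2S)-2-[(2S)-3-(tert-butyldimethylsilyloxy)-2-methylpropyl]-6-hydroxy-6-methyl-2H-pyran-3(6H)-one (both C9 epimers) | CC1(O)C=CC(=O)[C@H](C[C@H](C)CO[Si](C)(C)C(C)(C)C)O1 | intermediate
8 | allyltrimethylsilane | C=CC[Si](C)(C)C | starting material
9 | (2S,6S)-6-allyl-2-[(2S)-3-(tert-butyldimethylsilyloxy)-2-methylpropyl]-6-methyl-2H-pyran-3(6H)-one | C=CC[C@@]1(C)C=CC(=O)[C@H](C[C@H](C)CO[Si](C)(C)C(C)(C)C)O1 | intermediate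
10 | lithium (2S,6S)-6-allyl-2-[(2S)-3-(tert-butyldimethylsilyloxy)-2-methylpropyl]-6-methyl-5,6-dihydro-2H-pyran-3-olate | C=CC[C@@]1(C)CC=C(O[Li])[C@H](C[C@H](C)CO[Si](C)(C)C(C)(C)C)O1 | intermediate (not isolated)
11 | (2S,4S,6S)-6-allyl-2-[(2S)-3-(tert-butyldimethylsilyloxy)-2-methylpropyl]-4,6-dimethyldihydro-2H-pyran-3(4H)-one | C=CC[C@@]1(C)C[C@H](C)C(=O)[C@H](C[C@H](C)CO[Si](C)(C)C(C)(C)C)O1 | intermediate
12 | (2S,3S,4S,6S)-6-allyl-2-[(2S)-3-(tert-butyldimethylsilyloxy)-2-methylpropyl]-4,6-dimethyltetrahydro-2H-pyran-3-ol | C=CC[C@@]1(C)C[C@H](C)[C@H](O)[C@H](C[C@H](C)CO[Si](C)(C)C(C)(C)C)O1 | intermediate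
13 | (2S,3S,4S,6S)-6-allyl-3-(tert-butyldimethylsilyloxy)-2-[(2S)-3-(tert-butyldimethylsilyloxy)-2-methylpropyl]-4,6-dimethyltetrahydro-2H-pyran | C=CC[C@@]1(C)C[C@H](C)[C@H](O[Si](C)(C)C(C)(C)C)[C@H](C[C@H](C)CO[Si](C)(C)C(C)(C)C)O1 | intermediate
14 | (2S)-3-[(2S,3S,4S,6S)-6-allyl-3-(tert-butyldimethylsilyloxy)-4,6-dimethyltetrahydro-2H-pyran-2-yl]-2-methylpropan-1-ol | C=CC[C@@]1(C)C[C@H](C)[C@H](O[Si](C)(C)C(C)(C)C)[C@H](C[C@H](C)CO)O1 | intermediate
15 | (2S)-3-[(2S,3S,4S,6S)-6-allyl-3-(tert-butyldimethylsilyloxy)-4,6-dimethyltetrahydro-2H-pyran-2-yl]-2-methylpropanal | C=CC[C@@]1(C)C[C@H](C)[C@H](O[Si](C)(C)C(C)(C)C)[C@H](C[C@H](C)C=O)O1 | intermediate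
16 | (4S,5S)-6-[(2S,3S,4S,6S)-6-allyl-3-(tert-butyldimethylsilyloxy)-4,6-dimethyltetrahydro-2H-pyran-2-yl]-5-methylhex-1-en-4-ol | C=CC[C@@]1(C)C[C@H](C)[C@H](O[Si](C)(C)C(C)(C)C)[C@H](C[C@H](C)[C@@H](O)CC=C)O1 | intermediate
17 | 2-bromopentanoic acid (racemic) | CCCC(Br)C(=O)O | starting material
18 | 2-bromopentanoate of 16 at O16 (both epimers at the bromine-bearing carbon) | C=CC[C@@]1(C)C[C@H](C)[C@H](O[Si](C)(C)C(C)(C)C)[C@H](C[C@H](C)[C@@H](OC(=O)C(Br)CCC)CC=C)O1 | intermediate
19 | bromo ester dialdehyde (C7 and C18 aldehydes) | O=CC[C@@]1(C)C[C@H](C)[C@H](O[Si](C)(C)C(C)(C)C)[C@H](C[C@H](C)[C@@H](OC(=O)C(Br)CCC)CC=O)O1 | intermediate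
20 | trivalent samarium ester enolate of 19 (propyl cis to the samarium-bound oxygen) | O=CC[C@@]1(C)C[C@H](C)[C@H](O[Si](C)(C)C(C)(C)C)[C@H](C[C@H](C)[C@@H](O/C(O[Sm](I)I)=C/CCC)CC=O)O1 | intermediate (not isolated)
21 | (3R,4R,6S)-4-hydroxy-3-propyl-6-[(2S)-1-{(2S,3S,4S,6R)-3-(tert-butyldimethylsilyloxy)-4,6-dimethyl-6-(2-oxoethyl)tetrahydro-2H-pyran-2-yl}propan-2-yl]tetrahydro-2H-pyran-2-one | O=CC[C@@]1(C)C[C@H](C)[C@H](O[Si](C)(C)C(C)(C)C)[C@H](C[C@H](C)[C@@H]2C[C@@H](O)[C@@H](CCC)C(=O)O2)O1 | intermediate
22 | diethylphosphonoacetic acid | CCOP(=O)(CC(=O)O)OCC | starting material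
23 | diethylphosphonoacetate of 21 at the C18 oxygen | O=CC[C@@]1(C)C[C@H](C)[C@H](O[Si](C)(C)C(C)(C)C)[C@H](C[C@H](C)[C@@H]2C[C@@H](OC(=O)CP(=O)(OCC)OCC)[C@@H](CCC)C(=O)O2)O1 | intermediate
24 | (E)-macrocyclic enoate (13-membered lactone, C6=C7) bridged by the temporary δ-lactone | O=C3/C=C/C[C@@]1(C)C[C@H](C)[C@H](O[Si](C)(C)C(C)(C)C)[C@H](C[C@H](C)[C@@H]2C[C@@H](O3)[C@@H](CCC)C(=O)O2)O1 | intermediate
25 | saturated bis-lactone (6,7-dihydro-24) | O=C3CCC[C@@]1(C)C[C@H](C)[C@H](O[Si](C)(C)C(C)(C)C)[C@H](C[C@H](C)[C@@H]2C[C@@H](O3)[C@@H](CCC)C(=O)O2)O1 | intermediate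
26 | 12-O-tert-butyldimethylsilyl-(16S)-16-hydroxy-16-deoxo derivative of the target | CCC[C@H]1C(O)=C2CC[C@@]3(C)C[C@H](C)[C@H](O[Si](C)(C)C(C)(C)C)[C@H](C[C@H](C)[C@@H](O)C[C@H]1OC2=O)O3 | intermediate
27 | 12-O-tert-butyldimethylsilyl derivative of the target | CCC[C@H]1C(O)=C2CC[C@@]3(C)C[C@H](C)[C@H](O[Si](C)(C)C(C)(C)C)[C@H](C[C@H](C)C(=O)C[C@H]1OC2=O)O3 | intermediate
28 | target | CCC[C@H]1C(O)=C2CC[C@@]3(C)C[C@H](C)[C@H](O)[C@H](C[C@H](C)C(=O)C[C@H]1OC2=O)O3 | target

**Count**

Total steps: 20. Longest linear sequence: 20 steps (1 and 2 to 28).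

**Steps most likely to fail, with fallbacks**

1. Step 18 (acyl relay). The base may deprotonate C4 instead of C6, after which the C18 acyloxy group is lost by β-elimination, or the tetrahedral intermediate may revert instead of expelling the C16 alkoxide. Fallback, from 25 back to 26:
   - The δ-lactone, more reactive than the macrolactone, is opened with MeNH(OMe)·HCl and Me2AlCl to the C16-hydroxy Weinreb amide F1.
   - C16–OH is silylated with TESOTf and 2,6-lutidine to the triethylsilyl ether F2.
   - LiN(SiMe3)2 then closes the ring by Claisen attack of the C6 ester enolate on the Weinreb amide, whose α-proton is far less acidic and which has no tethered leaving group, giving the 16-O-triethylsilyl pyranone F3.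
   - PPTS in MeOH removes the triethylsilyl group selectively and the route is rejoined at 26.

2. Step 14 (key step). The β-acyloxy aldehyde may eliminate the bromopentanoate before cyclisation, an aldehyde may be reduced to a ketyl, or enolate geometry may be poorly controlled and erode the configuration at C4. Fallback, from 16 back to 21:
   - 16 is esterified with (E)-pent-2-enoic acid (DCC, DMAP) to the (E)-pent-2-enoate F4.
   - The two terminal alkenes are cleaved with OsO4 (cat.), NaIO4 and 2,6-lutidine, which spare the electron-poor enoate, to the enoate dialdehyde F5.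
   - A copper hydride reductive aldol cyclisation ([(Ph3P)CuH]6, toluene, −40 °C) delivers hydride to C3, and the copper enolate closes the same C4–C18 bond through the same six-membered chelate to reach 21.

3. Step 6 (reductive methylation). Hydride may add 1,2 instead of 1,4 at the enone, whose β-carbon lies next to the quaternary C9, and proton exchange between enolate and product may cause loss of regiocontrol or over-methylation. Fallback, from 9 back to 11:
   - Conjugate reduction with [(Ph3P)CuH]6 in toluene gives the saturated ketone F6.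
   - Kinetic deprotonation at the C11 methylene with LiN(i-Pr)2 at −78 °C, followed by MeI, then gives 11.

**Further compounds**

F1 | step 18 | C16-hydroxy Weinreb amide (δ-lactone of 25 opened at C5 with N,O-dimethylhydroxylamine) | O=C3CCC[C@@]1(C)C[C@H](C)[C@H](O[Si](C)(C)C(C)(C)C)[C@H](C[C@H](C)[C@@H](O)C[C@@H](O3)[C@@H](CCC)C(=O)N(C)OC)O1
F2 | step 18 | 16-O-triethylsilyl ether of F1 | O=C3CCC[C@@]1(C)C[C@H](C)[C@H](O[Si](C)(C)C(C)(C)C)[C@H](C[C@H](C)[C@@H](O[Si](CC)(CC)CC)C[C@@H](O3)[C@@H](CCC)C(=O)N(C)OC)O1
F3 | step 18 | 16-O-triethylsilyl ether of 26 | CCC[C@H]1C(O)=C2CC[C@@]3(C)C[C@H](C)[C@H](O[Si](C)(C)C(C)(C)C)[C@H](C[C@H](C)[C@@H](O[Si](CC)(CC)CC)C[C@H]1OC2=O)O3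
F4 | step 14 | (E)-pent-2-enoate of 16 at O16 | C=CC[C@@]1(C)C[C@H](C)[C@H](O[Si](C)(C)C(C)(C)C)[C@H](C[C@H](C)[C@@H](OC(=O)/C=C/CC)CC=C)O1
F5 | step 14 | enoate dialdehyde (C7 and C18 aldehydes) from F4 | O=CC[C@@]1(C)C[C@H](C)[C@H](O[Si](C)(C)C(C)(C)C)[C@H](C[C@H](C)[C@@H](OC(=O)/C=C/CC)CC=O)O1
F6 | step 6 | (2S,6R)-6-allyl-2-[(2S)-3-(tert-butyldimethylsilyloxy)-2-methylpropyl]-6-methyldihydro-2H-pyran-3(4H)-one | C=CC[C@@]1(C)CCC(=O)[C@H](C[C@H](C)CO[Si](C)(C)C(C)(C)C)O1
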